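The earlier runs and the new flask were computed for an exercise; scatter was added.

The easy step is one division: the last reading of the dawn run leaves 43.4% of its starting material, the limiting reagent by charge. I work with that fraction left throughout.

| flask | starting material | coupling partner | time |
|---|---|---|---|
| dawn | 0.400 M | 0.440 M |  |
| dusk | 0.240 M | 0.280 M |  |
| noon | 0.400 M | 0.660 M |  |
| midnight | 0.600 M | 0.440 M |  |
| summer | 1.20 M | 1.30 M | 50 min |

| run | time / min | [target] / M |
|---|---|---|
| dawn run | 2.0 | 0.0603 |
| dawn run | 4.5 | 0.1065 |
| dawn run | 10 | 0.1564 |
| dawn run | 22 | 0.2002 |
| dawn run | 50 | 0.2266 |
| dusk run | 2.0 | 0.0274 |
| dusk run | 4.5 | 0.0458 |
| dusk run | 10 | 0.0748 |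
| dusk run | 22 | 0.1057 |
| dusk run | 50 | 0.1291 |
| noon run | 2.0 | 0.0826 |
| noon run | 4.5 | 0.1380 |
| noon run | 10 | 0.1977 |
| noon run | 22 | 0.2429 |
| noon run | 50 | 0.2727 |
| midnight run | 2.0 | 0.0883 |
| midnight run | 4.5 | 0.1506 |
| midnight run | 10 | 0.2186 |
| midnight run | 22 | 0.2627 |
| midnight run | 50 | 0.2779 |

(standard deviation of a reading: 0.001 M)

- Overall: starting material + coupling partner -> target.
- Constant volume, constant temperature.
- "The second partner" is coupling partner.
- An order is taken over about fifteen percent of the charge, up and down.

* apparent order in [coupling partner] of the starting rate, round the charge of the dawn run (the rate where two percent of its starting material have turned into target)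
* apparent order in [starting material] of the starting rate, round the charge of the dawn run (the rate where two percent of its starting material have turned into target) (one fixed amount of target, the same in the runs compared)
* the dusk run starts with 0.160 M less of starting material and of coupling partner than the dawn run, and with no target. Compared where both hold the same amount of starting material, once fifteen percent of what the dusk run was charged with has turned into target, is the dusk run faster, slower or alike (within a tenth)?
* target in the summer run at 50 min, as a share of the starting material charged

For the orders and the comparison at equal starting material I stand with the forecast below; my own reckoning goes to the summer run. That run lies beyond the readings, so it needs a rule that moves it onto them. If the steps that count are bimolecular, two flasks with one ratio of charges trace one curve of fraction left against starting material charged times time, the charge clock. The summer run reads 60.0 M·min on this charge clock. The ratios of coupling partner to starting material are close: 1.10 in the dawn run, 1.17 in the dusk run, 1.08 in the summer run.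

I test the rule first. At 22 min the dawn run leaves 50.0%, and the same charge clock falls at 36.7 min in the dusk run.

Between its last two readings I take the fraction left in each run to fall as a power of time, and the exponent is the fall of its logarithm per unit of logarithmic time:

dawn exponent = 0.173

dusk exponent = 0.233

On that power, the dusk run at the same clock leaves 49.7%. These figures come from different flasks, so the agreement is a real check.

Two ways now lead to the summer run, each extending one run to the clock of 60.0 M·min:

from dawn, at 150 min: left = 35.9%

from dusk, at 250 min: left = 31.7%

They part, and the dusk way is the one that cheats. Its exponent is larger than the dawn exponent and was read at an earlier clock, though also at a higher ratio of charges; I read this as an exponent that shrinks as the clock advances. The dusk way also stretches it further. I commit to the dawn way, a share made of 64.1% for the summer run, and I hold even that on the high side.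

The forecast gives orders of 1 and 1, the dusk run faster, and 62% for the summer run, on the ground “That points to product inhibition”. Its share stands below mine.

The simulation gives orders of 1.0 in coupling partner and 1.1 in starting material, the dusk run faster, and 62.0% for the summer run.

    starting material + coupling partner → target + by-product (0.2202 L mol⁻¹ min⁻¹)
    2 coupling partner → lost reagent (0.1860 L mol⁻¹ min⁻¹)
    starting material + coupling partner + target → 2 target (0.2946 L² mol⁻² min⁻¹)

At 60.0 M·min the summer run leaves 38.0% of its starting material. The summer run without the conversion of two coupling partner into lost reagent leaves 0.551% at that clock, so this step is the main reason for the shortfall, with 99% of what is missing. I apply the clock to the dusk run: the dawn run makes target equal to half its charge at 21.6 min, which the clock turns into 36.1 min for the dusk run, whose own time is 35.5 min.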